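## Retrosynthetic overview

1. Target 16 comes from 15 by removal of three MOM groups. 15 comes from the ring-A salicylaldehyde 5 and the ring-B arylalkyne 13 by a formal [4+2] annulation in one flask: C3–C4 by rhodium-catalysed alkyne hydroacylation, then O1–C2 by a catalyst-controlled oxa-Michael closure that sets C2.
2. Enabling feature: O1 and the C4 carbonyl carbon of ring C sit on adjacent carbons (C8a, C4a) of ring A, so a salicylaldehyde can chelate rhodium through O1 and its formyl carbon. C2 is β to the C4 ketone, so O1 closes ring C by conjugate addition onto the new enone.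
3. 5 comes from 2,4,6-trihydroxybenzaldehyde 1 (bis-MOM, O-allyl, Claisen, cross-metathesis). The Claisen step leaves free only the phenol next to the prenyl group, which fixes the 8-prenyl pattern.
4. 13 comes from 3,4-dihydroxybenzaldehyde 6: 4-O-propargyl ether to the dimethylpyran ring, 8-O reverse-prenyl ether Claisen to the C7 prenyl group, MOM protection, alkyne homologation.
5. Ring order: rings A and B are bought; the dimethylpyran ring on ring B is formed first (step 6), ring C last (step 12).

Key step: step 12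

Assumption: the bifunctional thiourea used in step 12, quinine- or quinidine-derived, is the one that delivers the (2S) sense.

## Route

Step 1
Reactants: 1 2,4,6-trihydroxybenzaldehyde
Product: 2 2-hydroxy-4,6-bis(methoxymethoxy)benzaldehyde
Conditions: MOMCl (2.2 equiv), i-Pr2NEt, CH2Cl2, 0 °C to rt
Reagents that add atoms: chloromethyl methyl ether, COCCl
Why: Williamson-type acetal ether formation (MOM protection) should stop at the bis-ether because the last phenol is hydrogen-bonded to the formyl group and is the least nucleophilic.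

Step 2
Reactants: 2 2-hydroxy-4,6-bis(methoxymethoxy)benzaldehyde
Product: 3 2-(allyloxy)-4,6-bis(methoxymethoxy)benzaldehyde
Conditions: allyl bromide, K2CO3, DMF, 60 °C
Reagents that add atoms: allyl bromide, C=CCBr
Why: Williamson etherification of the chelated phenol proceeds under carbonate/DMF conditions once the other two phenols are blocked.

Step 3
Reactants: 3 2-(allyloxy)-4,6-bis(methoxymethoxy)benzaldehyde
Product: 4 3-allyl-2-hydroxy-4,6-bis(methoxymethoxy)benzaldehyde
Conditions: PhNEt2, 190 °C, sealed tube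
Reagents that add atoms: none
Why: The aromatic Claisen rearrangement ([3,3] shift then tautomerisation) can only end at C3, the one ortho carbon that carries hydrogen, and it frees exactly the phenol that lies next to the new allyl group.

Step 4
Reactants: 4 3-allyl-2-hydroxy-4,6-bis(methoxymethoxy)benzaldehyde
Product: 5 2-hydroxy-4,6-bis(methoxymethoxy)-3-(3-methylbut-2-en-1-yl)benzaldehyde
Conditions: 2-methylbut-2-ene (excess), second-generation Grubbs catalyst RuCl2(=CHPh)(PCy3)(H2IMes) (5 mol %), CH2Cl2, 40 °C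
Reagents that add atoms: 2-methylbut-2-ene, CC=C(C)C
Why: Olefin cross-metathesis of a terminal allyl arene with 2-methylbut-2-ene is a standard allyl-to-prenyl conversion that tolerates phenol, aldehyde and acetal groups.

Step 5
Reactants: 6 3,4-dihydroxybenzaldehyde
Product: 7 3-hydroxy-4-[(2-methylbut-3-yn-2-yl)oxy]benzaldehyde
Conditions: 3-chloro-3-methylbut-1-yne (1.05 equiv), K2CO3 (1.1 equiv), KI (cat.), CuI (cat.), DMF, 60 °C
Reagents that add atoms: 3-chloro-3-methylbut-1-yne, CC(C)(Cl)C#C
Why: Copper-assisted Williamson-type O-propargylation should occur at the 4-hydroxyl because this phenol, para to the formyl group, is the more acidic one and is the only one deprotonated by one equivalent of carbonate.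

Step 6
Reactants: 7 3-hydroxy-4-[(2-methylbut-3-yn-2-yl)oxy]benzaldehyde
Product: 8 8-hydroxy-2,2-dimethyl-2H-chromene-6-carbaldehyde
Conditions: PhNEt2, 180 °C
Reagents that add atoms: none
Why: The thermal aryl propargyl ether Claisen rearrangement/1,5-hydrogen shift/6π-oxa-electrocyclisation cascade builds the 2,2-dimethylpyran ring at C5, the only free ortho carbon of the ether oxygen.

Step 7
Reactants: 8 8-hydroxy-2,2-dimethyl-2H-chromene-6-carbaldehyde
Product: 9 2,2-dimethyl-8-[(2-methylbut-3-yn-2-yl)oxy]-2H-chromene-6-carbaldehyde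
Conditions: 3-chloro-3-methylbut-1-yne, DBU, CuCl2·2H2O (cat.), MeCN, 0 °C
Reagents that add atoms: 3-chloro-3-methylbut-1-yne, CC(C)(Cl)C#C
Why: Copper-catalysed O-alkylation of phenols with tertiary propargylic chlorides under amidine base is an established way to make 1,1-dimethylpropargyl aryl ethers at low temperature, well below the onset of the Claisen cascade.

Step 8
Reactants: 9 2,2-dimethyl-8-[(2-methylbut-3-yn-2-yl)oxy]-2H-chromene-6-carbaldehyde
Product: 10 2,2-dimethyl-8-[(2-methylbut-3-en-2-yl)oxy]-2H-chromene-6-carbaldehyde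
Conditions: H2 (1 atm), Pd/CaCO3 poisoned with Pb(OAc)2 (Lindlar catalyst), quinoline, EtOAc, rt
Reagents that add atoms: none
Why: Lindlar semihydrogenation reduces the terminal alkyne far faster than the hindered chromene double bond or the aldehyde.

Step 9
Reactants: 10 2,2-dimethyl-8-[(2-methylbut-3-en-2-yl)oxy]-2H-chromene-6-carbaldehyde
Product: 11 8-hydroxy-2,2-dimethyl-7-(3-methylbut-2-en-1-yl)-2H-chromene-6-carbaldehyde
Conditions: xylenes, 130 °C
Reagents that add atoms: none
Why: The aromatic Claisen rearrangement of a 1,1-dimethylallyl aryl ether delivers a normal prenyl group to C7, the only ortho carbon that carries hydrogen since C8a is part of the pyran ring.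

Step 10
Reactants: 11 8-hydroxy-2,2-dimethyl-7-(3-methylbut-2-en-1-yl)-2H-chromene-6-carbaldehyde
Product: 12 8-(methoxymethoxy)-2,2-dimethyl-7-(3-methylbut-2-en-1-yl)-2H-chromene-6-carbaldehyde
Conditions: MOMCl, i-Pr2NEt, CH2Cl2, 0 to 40 °C
Reagents that add atoms: chloromethyl methyl ether, COCCl
Why: MOM protection (Williamson-type acetal ether formation) masks the ring-B phenol so that the only free phenol in the key step is the one that must become O1.

Step 11
Reactants: 12 8-(methoxymethoxy)-2,2-dimethyl-7-(3-methylbut-2-en-1-yl)-2H-chromene-6-carbaldehyde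
Product: 13 6-ethynyl-8-(methoxymethoxy)-2,2-dimethyl-7-(3-methylbut-2-en-1-yl)-2H-chromene
Conditions: dimethyl (1-diazo-2-oxopropyl)phosphonate, K2CO3, MeOH, 0 °C to rt
Reagents that add atoms: dimethyl (1-diazo-2-oxopropyl)phosphonate, CC(=O)C(=[N+]=[N-])P(=O)(OC)OC
Why: Seyferth–Gilbert homologation with the Ohira–Bestmann reagent converts an aryl aldehyde into the terminal alkyne under mild carbonate conditions that leave the acetal, prenyl and chromene groups untouched.

Step 12
Reactants: 5 2-hydroxy-4,6-bis(methoxymethoxy)-3-(3-methylbut-2-en-1-yl)benzaldehyde; 13 6-ethynyl-8-(methoxymethoxy)-2,2-dimethyl-7-(3-methylbut-2-en-1-yl)-2H-chromene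
Product: 15 (2S)-5,7-bis(methoxymethoxy)-2-[8-(methoxymethoxy)-2,2-dimethyl-7-(3-methylbut-2-en-1-yl)-2H-chromen-6-yl]-8-(3-methylbut-2-en-1-yl)-2,3-dihydro-4H-chromen-4-one, via (E)-2'-hydroxychalcone 14 (not isolated)
Conditions: [Rh(cod)Cl]2 (2.5 mol %), 1,1'-bis(diphenylphosphino)ferrocene Fe(C5H4PPh2)2 (5 mol %), Na2CO3 (10 mol %), toluene, 80 °C; then −20 °C, 1-[3,5-bis(trifluoromethyl)phenyl]-3-(6'-methoxycinchonan-9-yl)thiourea (10 mol %, 9-epi, quinine- or quinidine-derived as appropriate for (2S)-15); then AcOH quench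
Reagents that add atoms: none
Why: Proposed new method: phenoxide-directed oxidative addition of the formyl C–H of 5 to monovalent rhodium gives a five-membered acyl rhodium hydride chelate, syn hydrometalation of the terminal alkyne of 13 with rhodium at the unsubstituted carbon and C–C reductive elimination give (E)-chalcone 14 (C3–C4 bond), and the bifunctional cinchona thiourea added to the same flask then deprotonates the chelated phenol with its quinuclidine while its thiourea hydrogen-bonds the C4 carbonyl, so that O1 adds to C2 (O1–C2 bond). The closest known reaction types are the one-pot rhodium-catalysed alkyne hydroacylation/oxa-Michael annulation of salicylaldehydes to racemic chroman-4-ones and the cinchona-thiourea-catalysed enantioselective oxa-Michael cyclisation of activated 2'-hydroxychalcone derivatives; their merger into an enantioselective relay on an unactivated chalcone is the new element. Ring C closes by a 6-endo-trig oxa-Michael addition. The C2 stereocentre is set by the chiral catalyst, which delivers its ion-paired phenoxide to one enantiotopic face of the enone, and it is preserved by working at low temperature and quenching with acid before reversible retro-Michael opening can erode it. The step needs linear regioselectivity in the hydroacylation (favoured by the terminal alkyne and by the ortho-prenyl group, which disfavours rhodium at the aryl-bearing carbon), chemoselectivity for the alkyne over the two trisubstituted prenyl alkenes and the hindered chromene alkene, and closure by the correct phenol, which is secured because only the oxygen next to the ring-A prenyl group is free.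

Step 13
Reactants: 15 (2S)-5,7-bis(methoxymethoxy)-2-[8-(methoxymethoxy)-2,2-dimethyl-7-(3-methylbut-2-en-1-yl)-2H-chromen-6-yl]-8-(3-methylbut-2-en-1-yl)-2,3-dihydro-4H-chromen-4-one
Product: 16 (2S)-5,7-dihydroxy-2-[8-hydroxy-2,2-dimethyl-7-(3-methylbut-2-en-1-yl)-2H-chromen-6-yl]-8-(3-methylbut-2-en-1-yl)-2,3-dihydro-4H-chromen-4-one
Conditions: 3 M aq HCl, MeOH, 50 °C, short reaction time
Reagents that add atoms: none
Why: Acid-catalysed acetal solvolysis removes all three MOM groups, and the C2 stereocentre should survive because flavanones racemise through base-mediated ring opening and not under dilute acid.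

## Compound list

1 | 2,4,6-trihydroxybenzaldehyde | O=Cc1c(O)cc(O)cc1O | starting material
2 | 2-hydroxy-4,6-bis(methoxymethoxy)benzaldehyde | O=Cc1c(O)cc(OCOC)cc1OCOC | intermediate
3 | 2-(allyloxy)-4,6-bis(methoxymethoxy)benzaldehyde | O=Cc1c(OCC=C)cc(OCOC)cc1OCOC | intermediate
4 | 3-allyl-2-hydroxy-4,6-bis(methoxymethoxy)benzaldehyde | O=Cc1c(O)c(CC=C)c(OCOC)cc1OCOC | intermediate
5 | 2-hydroxy-4,6-bis(methoxymethoxy)-3-(3-methylbut-2-en-1-yl)benzaldehyde | O=Cc1c(O)c(CC=C(C)C)c(OCOC)cc1OCOC | intermediate
6 | 3,4-dihydroxybenzaldehyde | O=Cc1ccc(O)c(O)c1 | starting material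
7 | 3-hydroxy-4-[(2-methylbut-3-yn-2-yl)oxy]benzaldehyde | O=Cc1ccc(OC(C)(C)C#C)c(O)c1 | intermediate
8 | 8-hydroxy-2,2-dimethyl-2H-chromene-6-carbaldehyde | O=Cc1cc2C=CC(C)(C)Oc2c(O)c1 | intermediate
9 | 2,2-dimethyl-8-[(2-methylbut-3-yn-2-yl)oxy]-2H-chromene-6-carbaldehyde | O=Cc1cc2C=CC(C)(C)Oc2c(OC(C)(C)C#C)c1 | intermediate
10 | 2,2-dimethyl-8-[(2-methylbut-3-en-2-yl)oxy]-2H-chromene-6-carbaldehyde | O=Cc1cc2C=CC(C)(C)Oc2c(OC(C)(C)C=C)c1 | intermediate
11 | 8-hydroxy-2,2-dimethyl-7-(3-methylbut-2-en-1-yl)-2H-chromene-6-carbaldehyde | O=Cc1cc2C=CC(C)(C)Oc2c(O)c1CC=C(C)C | intermediate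
12 | 8-(methoxymethoxy)-2,2-dimethyl-7-(3-methylbut-2-en-1-yl)-2H-chromene-6-carbaldehyde | O=Cc1cc2C=CC(C)(C)Oc2c(OCOC)c1CC=C(C)C | intermediate
13 | 6-ethynyl-8-(methoxymethoxy)-2,2-dimethyl-7-(3-methylbut-2-en-1-yl)-2H-chromene | C#Cc1cc2C=CC(C)(C)Oc2c(OCOC)c1CC=C(C)C | intermediate
14 | (E)-1-[2-hydroxy-4,6-bis(methoxymethoxy)-3-(3-methylbut-2-en-1-yl)phenyl]-3-[8-(methoxymethoxy)-2,2-dimethyl-7-(3-methylbut-2-en-1-yl)-2H-chromen-6-yl]prop-2-en-1-one | O=C(/C=C/c1cc2C=CC(C)(C)Oc2c(OCOC)c1CC=C(C)C)c1c(O)c(CC=C(C)C)c(OCOC)cc1OCOC | intermediate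
15 | (2S)-5,7-bis(methoxymethoxy)-2-[8-(methoxymethoxy)-2,2-dimethyl-7-(3-methylbut-2-en-1-yl)-2H-chromen-6-yl]-8-(3-methylbut-2-en-1-yl)-2,3-dihydro-4H-chromen-4-one | CC(C)=CCc1c([C@@H]2CC(=O)c3c(OCOC)cc(OCOC)c(CC=C(C)C)c3O2)cc2c(c1OCOC)OC(C)(C)C=C2 | intermediate
16 | (2S)-5,7-dihydroxy-2-[8-hydroxy-2,2-dimethyl-7-(3-methylbut-2-en-1-yl)-2H-chromen-6-yl]-8-(3-methylbut-2-en-1-yl)-2,3-dihydro-4H-chromen-4-one | CC(C)=CCc1c([C@@H]2CC(=O)c3c(O)cc(O)c(CC=C(C)C)c3O2)cc2c(c1O)OC(C)(C)C=C2 | target

## Step count and risks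

Total step count: 13. Longest linear sequence: 9 steps (steps 5 to 13, from 3,4-dihydroxybenzaldehyde 6).

Steps most likely to fail:

**Step 12 (Proposed new method).** The oxa-Michael stage may close with poor facial selectivity, the product may lose enantiopurity through reversible ring opening, or the hydroacylation may deliver the acyl group to the internal alkyne carbon. The fallback uses only known chemistry, sets out from 5 (and uses aldehyde 12, so step 11 is skipped) and comes back at 15. Addition of MeMgBr (THF, 0 °C) to 5 should give the racemic benzylic alcohol 1-[2-hydroxy-4,6-bis(methoxymethoxy)-3-(3-methylbut-2-en-1-yl)phenyl]ethan-1-ol F1. Oxidation with MnO2 (CH2Cl2, rt) should give the acetophenone 1-[2-hydroxy-4,6-bis(methoxymethoxy)-3-(3-methylbut-2-en-1-yl)phenyl]ethan-1-one F2. Claisen–Schmidt condensation of this ketone with 12 (KOH, EtOH, rt) should give chalcone 14 with unambiguous regiochemistry. Cyclisation with NaOAc in refluxing EtOH should give the racemic tris-MOM flavanone F3. Kinetic resolution by asymmetric transfer hydrogenation (RuCl(p-cymene)(TsDPEN), HCO2H/Et3N, EtOAc, with the TsDPEN enantiomer chosen so that the (2R)-ketone reacts faster) should reduce the unwanted enantiomer to the cis-(2R,4R)-flavan-4-ol F4. Unreacted (2S)-15 is then separated by chromatography.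

**Step 13.** Acid-promoted addition of the freed ortho phenols to the prenyl double bonds (chroman formation) may compete with acetal cleavage. The fallback sets out from 15 and comes back at 16. It replaces Brønsted-acid solvolysis by silyl transfer: TMSOTf and 2,2'-bipyridyl (CH2Cl2, 0 °C) should convert the aryl MOM ethers, through pyridinium-type intermediates, into the tris(trimethylsilyl) ether of the target F5. Hydrolysis with water at rt under near-neutral conditions should then give 16.

**Step 7.** Etherification of the hindered 8-hydroxyl with a tertiary propargylic electrophile may be slow and lose out to elimination of the chloride. The fallback sets out from 8 and comes back at 11, replacing steps 7 to 9 by the sequence already used for ring A. Allyl bromide/K2CO3 (DMF, 60 °C) should give 8-(allyloxy)-2,2-dimethyl-2H-chromene-6-carbaldehyde F6. Aromatic Claisen rearrangement (PhNEt2, 190 °C) should give 7-allyl-8-hydroxy-2,2-dimethyl-2H-chromene-6-carbaldehyde F7. Cross-metathesis with 2-methylbut-2-ene (second-generation Grubbs catalyst RuCl2(=CHPh)(PCy3)(H2IMes), CH2Cl2, 40 °C) should give 11.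

Further compounds
F1 | step 12 | 1-[2-hydroxy-4,6-bis(methoxymethoxy)-3-(3-methylbut-2-en-1-yl)phenyl]ethan-1-ol (racemic) | CC(O)c1c(O)c(CC=C(C)C)c(OCOC)cc1OCOC
F2 | step 12 | 1-[2-hydroxy-4,6-bis(methoxymethoxy)-3-(3-methylbut-2-en-1-yl)phenyl]ethan-1-one | CC(=O)c1c(O)c(CC=C(C)C)c(OCOC)cc1OCOC
F3 | step 12 | racemic 5,7-bis(methoxymethoxy)-2-[8-(methoxymethoxy)-2,2-dimethyl-7-(3-methylbut-2-en-1-yl)-2H-chromen-6-yl]-8-(3-methylbut-2-en-1-yl)-2,3-dihydro-4H-chromen-4-one | CC(C)=CCc1c(C2CC(=O)c3c(OCOC)cc(OCOC)c(CC=C(C)C)c3O2)cc2c(c1OCOC)OC(C)(C)C=C2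
F4 | step 12 | (2R,4R)-5,7-bis(methoxymethoxy)-2-[8-(methoxymethoxy)-2,2-dimethyl-7-(3-methylbut-2-en-1-yl)-2H-chromen-6-yl]-8-(3-methylbut-2-en-1-yl)-3,4-dihydro-2H-chromen-4-ol | CC(C)=CCc1c([C@H]2C[C@@H](O)c3c(OCOC)cc(OCOC)c(CC=C(C)C)c3O2)cc2c(c1OCOC)OC(C)(C)C=C2
F5 | step 13 | (2S)-2-[2,2-dimethyl-7-(3-methylbut-2-en-1-yl)-8-(trimethylsilyloxy)-2H-chromen-6-yl]-8-(3-methylbut-2-en-1-yl)-5,7-bis(trimethylsilyloxy)-2,3-dihydro-4H-chromen-4-one | CC(C)=CCc1c([C@@H]2CC(=O)c3c(O[Si](C)(C)C)cc(O[Si](C)(C)C)c(CC=C(C)C)c3O2)cc2c(c1O[Si](C)(C)C)OC(C)(C)C=C2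
F6 | step 7 | 8-(allyloxy)-2,2-dimethyl-2H-chromene-6-carbaldehyde | O=Cc1cc2C=CC(C)(C)Oc2c(OCC=C)c1
F7 | step 7 | 7-allyl-8-hydroxy-2,2-dimethyl-2H-chromene-6-carbaldehyde | O=Cc1cc2C=CC(C)(C)Oc2c(O)c1CC=C
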